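## The problem

The target 19 is a γ-butyrolactone (ring O1–C2(=O)–C3–C4–C5H2). C3 carries a 4-hydroxy-3-methoxybenzyl group (benzylic carbon C7) and C4 a 4-hydroxy-3-methoxybenzoyl group (ketone carbon C6); both centres are R and the substituents are trans.

The carbonyls C2 and C6 are 1,4-related, so the ring bond C3–C4 joins two carbons that are each α to a carbonyl. These are two donor positions, which no ordinary enolate-plus-electrophile pairing connects, the less so as C4 is secondary and also carries C5.

This same array makes the key step possible. C3 is the α-carbon of an acyl derivative (C2) and C4 the α-carbon of the aryl ketone (C6), so C3–C4 can be made by oxidative union of two enolates.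

The two stereocentres are unequal. H–C4 is α to the aryl ketone and far more acidic than H–C3 (α to the lactone), and trans is the more stable arrangement on the ring. Only C3 therefore needs absolute control; C4 can be relayed from it by equilibration.

The reverse side is that, once C3 is set, base strong enough to enolise the lactone must be avoided, because inversion at both centres in turn gives the enantiomer.

C5–O1 is β to the ketone. An open-chain ketone enolate with an acyloxy group on C5 would eliminate at once. In the closed ring the C5–O1 bond lies near the nodal plane of the C4 enolate (the reverse of a 5-endo-trig closure) and is much safer.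

The two guaiacyl phenols are acidic and easily oxidised, and the aryl ketone rules out hydrogenolytic unmasking. The phenols need groups that survive strong base and a one-electron oxidant and leave under mild, non-reductive conditions.

## Retrosynthesis

**19 ⇒ 18.** The two aryl O–Si bonds are cut. Silyl ethers are preferred to benzyl ethers (hydrogenolysis would endanger C6=O) and to further methyl ethers (not distinguishable from the two OMe groups). The skeleton is unchanged. The forward step needs only near-neutral fluoride.

**18 ⇒ 15 (through 17 and 16).** The acyl–oxygen bond C2–O1 is cut and the configuration at C4 is deliberately given up. Compound 15 is an open-chain γ-silyloxy imide in which only C3 is defined. Ring closure by acyl transfer is the safest lactone formation, the auxiliary 4 serves as its own leaving group, and C4 is set by equilibrium once the ring exists. The forward step must free the primary alcohol selectively, close the ring (5-exo-trig) and equilibrate C4 without touching C3.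

**15 ⇒ 6 + 12 (as enolates 13 and 14).** The C3–C4 bond is cut. The neighbouring cuts are weaker:
- Cutting C4–C6 or C3–C7 keeps the ring, needs a masked acyl anion, and deposits the stereochemical information on the labile centre C4.
- Cutting C4–C5 (formaldehyde aldol) needs selective ketone enolisation next to an epimerisable imide centre.

The C3–C4 cut divides the molecule into two ten-carbon halves, each two or three steps from purchased material, and lets the auxiliary on 6 set the robust centre C3. The forward reaction must favour cross- over homo-coupling, control the face of 13, and keep the β-silyloxy group of 14 in place.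

**6 ⇒ 3 + 4; 3 ⇒ 1.** The N–acyl bond is cut (forward by way of mixed anhydride 5), then the aryl O–Si bond (forward by way of silyl ester 2). Both are routine.

**12 ⇒ 11 ⇒ 8 (as 10) + 9; 8 ⇒ 7.** The aryl–C6 bond is cut. A halogen-defined aryl nucleophile fixes the substitution pattern, which electrophilic acylation of a guaiacol derivative would not deliver para to the protected oxygen. The forward steps are bromine–lithium exchange, addition to aldehyde 9 and oxidation.

## Roads not taken

**Alternative 1:** The most obvious cut removes both exocyclic bonds, C4–C6 and C3–C7, from an intact butenolide. The forward key step is conjugate addition of lithiated 2-[4-(tert-butyldimethylsilyloxy)-3-methoxyphenyl]-1,3-dithiane A1 (a masked aroyl anion) to furan-2(5H)-one A2, with trapping of the lactone enolate by [4-(bromomethyl)-2-methoxyphenoxy](tert-butyl)dimethylsilane A3. This gives the trans dithianyl lactone A4, and dithiane hydrolysis gives 18. The chosen plan is better for three reasons: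
- A2 is achiral, so A4 is racemic. Absolute control needs a chiral 5-alkoxybutenolide, whose acetal carbon must later be reduced to C5 through ring opening and re-closure.
- All stereochemical information is placed at C4, the centre that becomes labile as soon as the ketone is unmasked.
- Masking and unmasking the ketone costs two operations that form no skeletal bond, and dithiane removal needs electrophilic or oxidising reagents beside two electron-rich arenes.

**Alternative 2:** C3–C4 is cut as a [3,3]-sigmatropic bond. The forward key step is an Ireland–Claisen rearrangement of the 2-arylallyl ester A5 to the pentenoic acid A6, whose 1,1-disubstituted styrene is an aroyl group in disguise (ozonolysis); lactonisation then gives 18. The chosen plan is better for three reasons: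
- The rearrangement sets only relative configuration, which this target corrects for itself through C4. It sets no absolute configuration, since the allylic carbon of A5 is a CH2 group with nothing to transfer.
- An enantioselective version needs a stoichiometric chiral boron reagent, or a secondary allylic alcohol whose extra carbon must be excised.
- A5 needs a stereodefined trisubstituted 2-arylbutenediol (several steps), and ozonolysis would run beside two electron-rich arenes.

**Alternative 3:** Both stereocentres are erased into the planar tetrasubstituted butenolide A7. The forward key step is catalyst-controlled hydrogenation (for example H2 and Ru(OAc)2(BINAP), its enantiomer chosen for the 3R,4S product) to the cis lactone A8, followed by epimerisation at C4 to 18. The chosen plan is better for three reasons: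
- The whole skeleton of A7 must first be assembled by chemistry that creates no stereocentre, so the key step forms no carbon–carbon bond and its precursor is as complex as its product.
- Enantioselective hydrogenation of a tetrasubstituted alkene carrying two acceptor groups is the least developed class.
- In conjugate-reduction mode hydride may go to C4 instead of C3, and only delivery to C3 leaves durable information.

Key step: step 6

Remark: compounds 1, 4, 7 and 9 are taken as purchased; TBS = tert-butyldimethylsilyl; C3–C7 labels follow the numbering of the first section, also for open-chain intermediates where stated.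

## Route

Step 1
Reactants: 1 3-(4-hydroxy-3-methoxyphenyl)propanoic acid
Product: 3 3-[4-(tert-butyldimethylsilyloxy)-3-methoxyphenyl]propanoic acid, via silyl ester 2 (not isolated)
Conditions: TBSCl (2.4 equiv), imidazole, DMF, rt; then AcOH/THF/H2O, rt
Reagents that add atoms: tert-butyldimethylsilyl chloride, CC(C)(C)[Si](C)(C)Cl
Why: Standard silylation of phenol and acid; the silyl ester is far more labile to aqueous acid than the aryl silyl ether and should be hydrolysed selectively.

Step 2
Reactants: 3 3-[4-(tert-butyldimethylsilyloxy)-3-methoxyphenyl]propanoic acid; 4 (S)-4-benzyloxazolidin-2-one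
Product: 6 (S)-4-benzyl-3-{3-[4-(tert-butyldimethylsilyloxy)-3-methoxyphenyl]propanoyl}oxazolidin-2-one, via mixed pivalic anhydride 5 (not isolated)
Conditions: PivCl, Et3N, THF, −20 °C; then 4, LiCl, −20 °C to rt
Reagents that add atoms: none
Why: N-acylation of the oxazolidinone through a mixed anhydride under LiCl/Et3N activation; no stereocentre is formed and the (S) centre of the auxiliary is purchased.

Step 3
Reactants: 7 4-bromo-2-methoxyphenol
Product: 8 (4-bromo-2-methoxyphenoxy)(tert-butyl)dimethylsilane
Conditions: TBSCl, imidazole, DMF, rt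
Reagents that add atoms: tert-butyldimethylsilyl chloride, CC(C)(C)[Si](C)(C)Cl
Why: Standard phenol silylation; the silyl ether is para to bromine, so the later aryllithium has no ortho O–Si group that could migrate to carbon.

Step 4
Reactants: 8 (4-bromo-2-methoxyphenoxy)(tert-butyl)dimethylsilane; 9 3-(tert-butyldimethylsilyloxy)propanal
Product: 11 rac-3-(tert-butyldimethylsilyloxy)-1-[4-(tert-butyldimethylsilyloxy)-3-methoxyphenyl]propan-1-ol, via aryllithium 10 (not isolated)
Conditions: n-BuLi, THF, −78 °C; then 9, −78 °C; aq. NH4Cl
Reagents that add atoms: none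
Why: Bromine–lithium exchange followed by 1,2-addition to the aldehyde; the carbinol centre is racemic and is removed by oxidation in the next step.

Step 5
Reactants: 11 rac-3-(tert-butyldimethylsilyloxy)-1-[4-(tert-butyldimethylsilyloxy)-3-methoxyphenyl]propan-1-ol
Product: 12 3-(tert-butyldimethylsilyloxy)-1-[4-(tert-butyldimethylsilyloxy)-3-methoxyphenyl]propan-1-one
Conditions: Dess–Martin periodinane, NaHCO3, CH2Cl2, 0 °C to rt
Reagents that add atoms: none
Why: Dess–Martin oxidation of a benzylic alcohol under buffered, non-basic conditions, so that the β-silyloxy ketone is not exposed to elimination.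

Step 6
Reactants: 6 (S)-4-benzyl-3-{3-[4-(tert-butyldimethylsilyloxy)-3-methoxyphenyl]propanoyl}oxazolidin-2-one; 12 3-(tert-butyldimethylsilyloxy)-1-[4-(tert-butyldimethylsilyloxy)-3-methoxyphenyl]propan-1-one
Product: 15 (4S)-4-benzyl-3-{(2R,3RS)-2-[4-(tert-butyldimethylsilyloxy)-3-methoxybenzyl]-3-[(tert-butyldimethylsilyloxy)methyl]-4-[4-(tert-butyldimethylsilyloxy)-3-methoxyphenyl]-4-oxobutanoyl}oxazolidin-2-one, via imide lithium Z-enolate 13 (not isolated), via ketone lithium Z-enolate 14 (not isolated)
Conditions: 6 (1.0 equiv) and 12 (1.5 equiv) added to LiN(iPr)2 (LDA, 2.6 equiv), THF, −78 °C; then Fe(acac)3 (2.6 equiv), THF, −78 °C to rt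
Reagents that add atoms: none
Why: Oxidative enolate heterocoupling: LDA converts 6 into the chelated Z-enolate 13 and 12 into enolate 14, Fe(acac)3 (trivalent iron, a one-electron oxidant) oxidises one enolate to an α-carbonyl radical (free or iron-bound), the second enolate captures it at carbon, and a second equivalent of Fe(acac)3 oxidises the resulting radical anion to the 1,4-dicarbonyl compound 15. The closest known reaction type is the intermolecular oxidative cross-coupling of N-acyl oxazolidinone lithium enolates with ketone lithium enolates by soluble trivalent iron or divalent copper salts. No ring is closed; the step makes the C3–C4 bond (lactone numbering) between two α-carbons of like polarity and brings all carbons of the target together. The new centre next to the imide (C3 of the lactone) is controlled by the auxiliary: in the lithium-chelated Z-enolate 13 the benzyl group on the oxazolidinone covers one face, and bond formation on the open face should give (2R), the same sense as in alkylations of this enolate. The second new centre (C4 of the lactone, α to the aryl ketone) forms without control and is left as a mixture on purpose, because step 7 equilibrates it. The step needs cross- over homo-coupling, which the structural and electronic difference between an imide enolate and an aryl ketone enolate (different oxidation potentials, mixed aggregates) favours and the excess of 12 supports. It also needs the β-oxygen of 14 to stay in place, which the poor leaving-group ability of a silanolate and the low temperature up to the point of oxidation secure, and it needs phenols that cannot be oxidised, which the aryl silyl ethers provide.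

Step 7
Reactants: 15 (4S)-4-benzyl-3-{(2R,3RS)-2-[4-(tert-butyldimethylsilyloxy)-3-methoxybenzyl]-3-[(tert-butyldimethylsilyloxy)methyl]-4-[4-(tert-butyldimethylsilyloxy)-3-methoxyphenyl]-4-oxobutanoyl}oxazolidin-2-one
Product: 18 (3R,4R)-4-[4-(tert-butyldimethylsilyloxy)-3-methoxybenzoyl]-3-[4-(tert-butyldimethylsilyloxy)-3-methoxybenzyl]dihydrofuran-2(3H)-one, via hydroxy imide 16 (not isolated), via lactone C4-epimer mixture 17 (not isolated)
Conditions: CSA (0.2 equiv), MeOH/CH2Cl2 (1:1), 0 °C to rt; aq. NaHCO3 wash; then DBU (0.1 equiv), CH2Cl2, rt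
Reagents that add atoms: none
Why: Acid-catalysed methanolysis frees only the primary alcohol (aryl silyl ethers are much slower under acid), and the γ-hydroxy imide 16 lactonises by 5-exo-trig acyl transfer with release of auxiliary 4. Catalytic DBU then enolises only the ketone α-position C4 (H–C3 is several pK units less acidic), so both C4 epimers should converge on the more stable trans lactone, a thermodynamic relay from C3. Opening of the ring by β-elimination would be the reverse of a 5-endo-trig closure and is stereoelectronically disfavoured.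

Step 8
Reactants: 18 (3R,4R)-4-[4-(tert-butyldimethylsilyloxy)-3-methoxybenzoyl]-3-[4-(tert-butyldimethylsilyloxy)-3-methoxybenzyl]dihydrofuran-2(3H)-one
Product: 19 (3R,4R)-4-(4-hydroxy-3-methoxybenzoyl)-3-(4-hydroxy-3-methoxybenzyl)dihydrofuran-2(3H)-one
Conditions: KHF2 (3 equiv), MeOH, rt
Reagents that add atoms: none
Why: Bifluoride cleaves phenolic silyl ethers under near-neutral conditions without reduction or strong base; C3 is not touched and C4 is already in its thermodynamic configuration.

## Compound list

1 | 3-(4-hydroxy-3-methoxyphenyl)propanoic acid | COc1cc(CCC(=O)O)ccc1O | starting material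
2 | tert-butyldimethylsilyl 3-[4-(tert-butyldimethylsilyloxy)-3-methoxyphenyl]propanoate | COc1cc(CCC(=O)O[Si](C)(C)C(C)(C)C)ccc1O[Si](C)(C)C(C)(C)C | intermediate
3 | 3-[4-(tert-butyldimethylsilyloxy)-3-methoxyphenyl]propanoic acid | COc1cc(CCC(=O)O)ccc1O[Si](C)(C)C(C)(C)C | intermediate
4 | (S)-4-benzyloxazolidin-2-one | O=C1N[C@@H](Cc2ccccc2)CO1 | starting material
5 | 3-[4-(tert-butyldimethylsilyloxy)-3-methoxyphenyl]propanoic pivalic anhydride | COc1cc(CCC(=O)OC(=O)C(C)(C)C)ccc1O[Si](C)(C)C(C)(C)C | intermediate
6 | (S)-4-benzyl-3-{3-[4-(tert-butyldimethylsilyloxy)-3-methoxyphenyl]propanoyl}oxazolidin-2-one | COc1cc(CCC(=O)N2[C@@H](Cc3ccccc3)COC2=O)ccc1O[Si](C)(C)C(C)(C)C | intermediate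
7 | 4-bromo-2-methoxyphenol | COc1cc(Br)ccc1O | starting material
8 | (4-bromo-2-methoxyphenoxy)(tert-butyl)dimethylsilane | COc1cc(Br)ccc1O[Si](C)(C)C(C)(C)C | intermediate
9 | 3-(tert-butyldimethylsilyloxy)propanal | O=CCCO[Si](C)(C)C(C)(C)C | starting material
10 | [4-(tert-butyldimethylsilyloxy)-3-methoxyphenyl]lithium | [Li]c1ccc(O[Si](C)(C)C(C)(C)C)c(OC)c1 | intermediate
11 | rac-3-(tert-butyldimethylsilyloxy)-1-[4-(tert-butyldimethylsilyloxy)-3-methoxyphenyl]propan-1-ol | COc1cc(C(O)CCO[Si](C)(C)C(C)(C)C)ccc1O[Si](C)(C)C(C)(C)C | intermediate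
12 | 3-(tert-butyldimethylsilyloxy)-1-[4-(tert-butyldimethylsilyloxy)-3-methoxyphenyl]propan-1-one | COc1cc(C(=O)CCO[Si](C)(C)C(C)(C)C)ccc1O[Si](C)(C)C(C)(C)C | intermediate
13 | lithium (Z)-enolate of imide 6 | [Li]O/C(=C\Cc1ccc(O[Si](C)(C)C(C)(C)C)c(OC)c1)N1[C@@H](Cc2ccccc2)COC1=O | intermediate
14 | lithium (Z)-enolate of ketone 12 | [Li]O/C(=C\CO[Si](C)(C)C(C)(C)C)c1ccc(O[Si](C)(C)C(C)(C)C)c(OC)c1 | intermediate
15 | (4S)-4-benzyl-3-{(2R,3RS)-2-[4-(tert-butyldimethylsilyloxy)-3-methoxybenzyl]-3-[(tert-butyldimethylsilyloxy)methyl]-4-[4-(tert-butyldimethylsilyloxy)-3-methoxyphenyl]-4-oxobutanoyl}oxazolidin-2-one (both epimers at C3 of the chain) | COc1cc(C[C@@H](C(=O)N2[C@@H](Cc3ccccc3)COC2=O)C(CO[Si](C)(C)C(C)(C)C)C(=O)c2ccc(O[Si](C)(C)C(C)(C)C)c(OC)c2)ccc1O[Si](C)(C)C(C)(C)C | intermediate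
16 | (4S)-4-benzyl-3-{(2R,3RS)-2-[4-(tert-butyldimethylsilyloxy)-3-methoxybenzyl]-3-(hydroxymethyl)-4-[4-(tert-butyldimethylsilyloxy)-3-methoxyphenyl]-4-oxobutanoyl}oxazolidin-2-one | COc1cc(C[C@@H](C(=O)N2[C@@H](Cc3ccccc3)COC2=O)C(CO)C(=O)c2ccc(O[Si](C)(C)C(C)(C)C)c(OC)c2)ccc1O[Si](C)(C)C(C)(C)C | intermediate
17 | (3R,4RS)-4-[4-(tert-butyldimethylsilyloxy)-3-methoxybenzoyl]-3-[4-(tert-butyldimethylsilyloxy)-3-methoxybenzyl]dihydrofuran-2(3H)-one (both C4 epimers) | COc1cc(C[C@H]2C(=O)OCC2C(=O)c2ccc(O[Si](C)(C)C(C)(C)C)c(OC)c2)ccc1O[Si](C)(C)C(C)(C)C | intermediate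
18 | (3R,4R)-4-[4-(tert-butyldimethylsilyloxy)-3-methoxybenzoyl]-3-[4-(tert-butyldimethylsilyloxy)-3-methoxybenzyl]dihydrofuran-2(3H)-one | COc1cc(C[C@H]2C(=O)OC[C@@H]2C(=O)c2ccc(O[Si](C)(C)C(C)(C)C)c(OC)c2)ccc1O[Si](C)(C)C(C)(C)C | intermediate
19 | (3R,4R)-4-(4-hydroxy-3-methoxybenzoyl)-3-(4-hydroxy-3-methoxybenzyl)dihydrofuran-2(3H)-one | COc1cc(C[C@H]2C(=O)OC[C@@H]2C(=O)c2ccc(O)c(OC)c2)ccc1O | target

## Step count and risk

Total: 8 steps. Longest linear sequence: 6 steps (steps 3, 4, 5, 6, 7, 8 from 7); the imide branch (steps 1, 2) joins at step 6.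

**Step 6 (key step).**
- What may go wrong: homocoupling of either enolate may outrun the cross-coupling, since both enolates and both radicals share one pool.
- The enolisable product may be oxidised further to the ene-dione.
- Silanolate may be lost from 14 by β-elimination if the mixture warms before the oxidant has acted.
- Facial discrimination at 13 may be incomplete, or the centre next to the imide may epimerise under residual base during warming.
- First adjustment: change the oxidant to copper bis(2-ethylhexanoate).
- Fallback (sequential construction instead of direct union), setting out from 8 and 6 and returning at 16: Aryllithium 10, made from 8 as in step 4, is acylated with N-methoxy-N-methylacetamide to give 1-[4-(tert-butyldimethylsilyloxy)-3-methoxyphenyl]ethan-1-one F1. This is brominated (PhNMe3Br3, THF, 0 °C) to 2-bromo-1-[4-(tert-butyldimethylsilyloxy)-3-methoxyphenyl]ethan-1-one F2. The sodium enolate of 6 (NaN(SiMe3)2, THF, −78 °C) is alkylated with F2 under auxiliary control to give (4S)-4-benzyl-3-{(2R)-2-[4-(tert-butyldimethylsilyloxy)-3-methoxybenzyl]-4-[4-(tert-butyldimethylsilyloxy)-3-methoxyphenyl]-4-oxobutanoyl}oxazolidin-2-one F3. Soft enolisation of the aryl ketone (Me3SiOTf, Et3N, CH2Cl2, −78 °C) gives its (Z)-trimethylsilyl enol ether F4. Mukaiyama hydroxymethylation with aqueous formaldehyde and Yb(OTf)3 then gives 16, and the route continues with the lactonisation and equilibration of step 7.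

**Step 7.**
- What may go wrong: acyl transfer to the freed alcohol may be slower than methanolysis or attack at the ring carbonyl of the auxiliary.
- Equilibration may go beyond C4: the lactone may enolise at C3 on long contact with DBU, which would erode enantiopurity, or the ring may open by base-induced β-elimination.
- Fallback (auxiliary removed before ring closure, no base), setting out from 15 and returning at 18: Sm(OTf)3-catalysed methanolysis of 15 gives methyl (2R,3RS)-2-[4-(tert-butyldimethylsilyloxy)-3-methoxybenzyl]-3-[(tert-butyldimethylsilyloxy)methyl]-4-[4-(tert-butyldimethylsilyloxy)-3-methoxyphenyl]-4-oxobutanoate F5 and recovered 4. TsOH in MeOH, then in toluene at 60 °C, removes the primary silyl group, closes the lactone with loss of methanol, and equilibrates C4 through the ketone enol to give 18. The enol pathway is open to the aryl ketone but not to the lactone.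

**Step 8.**
- What may go wrong: fluoride, or the phenoxide formed during desilylation, may act as base on the finished lactone, causing ring methanolysis or scrambling at C4 and then C3.
- Fallback (phenols freed before the ring and the C4 configuration exist), setting out from 15 and returning at 19: KHF2 in MeOH cleaves only the two aryl silyl ethers of 15 to give (4S)-4-benzyl-3-{(2R,3RS)-3-[(tert-butyldimethylsilyloxy)methyl]-2-(4-hydroxy-3-methoxybenzyl)-4-(4-hydroxy-3-methoxyphenyl)-4-oxobutanoyl}oxazolidin-2-one F6. CSA in MeOH then frees the primary alcohol, and lactonisation with release of 4 gives (3R,4RS)-4-(4-hydroxy-3-methoxybenzoyl)-3-(4-hydroxy-3-methoxybenzyl)dihydrofuran-2(3H)-one F7. Acid-catalysed enol equilibration (TsOH, MeCN, 50 °C) converts F7 into 19.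

## Further compounds

F1 | step 6 | 1-[4-(tert-butyldimethylsilyloxy)-3-methoxyphenyl]ethan-1-one | COc1cc(C(C)=O)ccc1O[Si](C)(C)C(C)(C)C
F2 | step 6 | 2-bromo-1-[4-(tert-butyldimethylsilyloxy)-3-methoxyphenyl]ethan-1-one | COc1cc(C(=O)CBr)ccc1O[Si](C)(C)C(C)(C)C
F3 | step 6 | (4S)-4-benzyl-3-{(2R)-2-[4-(tert-butyldimethylsilyloxy)-3-methoxybenzyl]-4-[4-(tert-butyldimethylsilyloxy)-3-methoxyphenyl]-4-oxobutanoyl}oxazolidin-2-one | COc1cc(C[C@@H](C(=O)N2[C@@H](Cc3ccccc3)COC2=O)CC(=O)c2ccc(O[Si](C)(C)C(C)(C)C)c(OC)c2)ccc1O[Si](C)(C)C(C)(C)C
F4 | step 6 | (Z)-trimethylsilyl enol ether of F3 | COc1cc(C[C@@H](C(=O)N2[C@@H](Cc3ccccc3)COC2=O)/C=C(\O[Si](C)(C)C)c2ccc(O[Si](C)(C)C(C)(C)C)c(OC)c2)ccc1O[Si](C)(C)C(C)(C)C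
F5 | step 7 | methyl (2R,3RS)-2-[4-(tert-butyldimethylsilyloxy)-3-methoxybenzyl]-3-[(tert-butyldimethylsilyloxy)methyl]-4-[4-(tert-butyldimethylsilyloxy)-3-methoxyphenyl]-4-oxobutanoate | COc1cc(C[C@@H](C(=O)OC)C(CO[Si](C)(C)C(C)(C)C)C(=O)c2ccc(O[Si](C)(C)C(C)(C)C)c(OC)c2)ccc1O[Si](C)(C)C(C)(C)C
F6 | step 8 | (4S)-4-benzyl-3-{(2R,3RS)-3-[(tert-butyldimethylsilyloxy)methyl]-2-(4-hydroxy-3-methoxybenzyl)-4-(4-hydroxy-3-methoxyphenyl)-4-oxobutanoyl}oxazolidin-2-one | COc1cc(C[C@@H](C(=O)N2[C@@H](Cc3ccccc3)COC2=O)C(CO[Si](C)(C)C(C)(C)C)C(=O)c2ccc(O)c(OC)c2)ccc1O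
F7 | step 8 | (3R,4RS)-4-(4-hydroxy-3-methoxybenzoyl)-3-(4-hydroxy-3-methoxybenzyl)dihydrofuran-2(3H)-one (both C4 epimers) | COc1cc(C[C@H]2C(=O)OCC2C(=O)c2ccc(O)c(OC)c2)ccc1O
A1 | alternative 1 | 2-[4-(tert-butyldimethylsilyloxy)-3-methoxyphenyl]-1,3-dithiane | COc1cc(C2SCCCS2)ccc1O[Si](C)(C)C(C)(C)C
A2 | alternative 1 | furan-2(5H)-one | O=C1OCC=C1
A3 | alternative 1 | [4-(bromomethyl)-2-methoxyphenoxy](tert-butyl)dimethylsilane | COc1cc(CBr)ccc1O[Si](C)(C)C(C)(C)C
A4 | alternative 1 | racemic trans-3-[4-(tert-butyldimethylsilyloxy)-3-methoxybenzyl]-4-{2-[4-(tert-butyldimethylsilyloxy)-3-methoxyphenyl]-1,3-dithian-2-yl}dihydrofuran-2(3H)-one (one enantiomer drawn) | COc1cc(C[C@H]2C(=O)OC[C@@H]2C3(SCCCS3)c3ccc(O[Si](C)(C)C(C)(C)C)c(OC)c3)ccc1O[Si](C)(C)C(C)(C)C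
A5 | alternative 2 | (E)-4-(tert-butyldimethylsilyloxy)-2-[4-(tert-butyldimethylsilyloxy)-3-methoxyphenyl]but-2-en-1-yl 3-[4-(tert-butyldimethylsilyloxy)-3-methoxyphenyl]propanoate | COc1cc(CCC(=O)OC/C(=C/CO[Si](C)(C)C(C)(C)C)c2ccc(O[Si](C)(C)C(C)(C)C)c(OC)c2)ccc1O[Si](C)(C)C(C)(C)C
A6 | alternative 2 | racemic 2-[4-(tert-butyldimethylsilyloxy)-3-methoxybenzyl]-3-[(tert-butyldimethylsilyloxy)methyl]-4-[4-(tert-butyldimethylsilyloxy)-3-methoxyphenyl]pent-4-enoic acid | COc1cc(CC(C(=O)O)C(CO[Si](C)(C)C(C)(C)C)C(=C)c2ccc(O[Si](C)(C)C(C)(C)C)c(OC)c2)ccc1O[Si](C)(C)C(C)(C)C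
A7 | alternative 3 | 4-[4-(tert-butyldimethylsilyloxy)-3-methoxybenzoyl]-3-[4-(tert-butyldimethylsilyloxy)-3-methoxybenzyl]furan-2(5H)-one | COc1cc(CC2=C(C(=O)c3ccc(O[Si](C)(C)C(C)(C)C)c(OC)c3)COC2=O)ccc1O[Si](C)(C)C(C)(C)C
A8 | alternative 3 | (3R,4S)-4-[4-(tert-butyldimethylsilyloxy)-3-methoxybenzoyl]-3-[4-(tert-butyldimethylsilyloxy)-3-methoxybenzyl]dihydrofuran-2(3H)-one | COc1cc(C[C@H]2C(=O)OC[C@H]2C(=O)c2ccc(O[Si](C)(C)C(C)(C)C)c(OC)c2)ccc1O[Si](C)(C)C(C)(C)C
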